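**Retrosynthetic overview**
- The five-membered ring of the indenone is closed last, by intramolecular aldol condensation of a 1,2-diacylbenzene (aryl-CH2-CO-aryl' with an ortho aroyl group). This ketone is unmasked by acid from a C2-symmetric 1,2-diaryl-1,2-diol acetonide.
- Both pentasubstituted hydroquinone rings are made first and at the same time, by a two-directional Diels–Alder/ring-opening aromatisation of a tartrate-derived bis-ynone with two molecules of a 4-methyl-2-silyloxyfuran. The silyl group left on one oxygen of each ring makes the later O-methylation unambiguous.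
- The bis-ynone comes from acyl Sonogashira coupling of 4,5-diethynyl-2,2-dimethyl-1,3-dioxolane with 2,6-dimethoxybenzoyl chloride; the two 2,6-dimethoxyphenyl rings are bought.
- Ring order: the two benzene rings (rings A and B) together in step 4, then the five-membered ring in step 6.

Assumption: the target SMILES has no stereocentre and no stereodescriptor, so acredinone A is made as the single achiral constitution shown; the hindered aryl–carbon axes are left uncontrolled.

The route is a paper design; no step has been run, and steps 4 and 6 carry most of the risk.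

**Step 1**
Reactants: 1 dimethyl (4R,5R)-2,2-dimethyl-1,3-dioxolane-4,5-dicarboxylate (dimethyl 2,3-O-isopropylidene-L-tartrate)
Product: 3 (4S,5S)-4,5-diethynyl-2,2-dimethyl-1,3-dioxolane, via dialdehyde 2 (not isolated)
Conditions: DIBAL-H (2.2 equiv), CH2Cl2, −78 °C; then MeOH, K2CO3, Bestmann–Ohira reagent, −78 °C to rt
Reagents that add atoms: Bestmann–Ohira reagent, dimethyl (1-diazo-2-oxopropyl)phosphonate, CC(=O)C(=[N+]=[N-])P(=O)(OC)OC
Why: One-pot DIBAL-H half-reduction of the esters followed by Seyferth–Gilbert (Ohira–Bestmann) homologation of the aldehydes is an established ester-to-alkyne conversion; no stereocentre is made, the trans-dioxolane is carried through (the descriptor changes only because the CIP ranking changes) and both centres are removed in step 6.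

**Step 2**
Reactants: 3 (4S,5S)-4,5-diethynyl-2,2-dimethyl-1,3-dioxolane; 4 2,6-dimethoxybenzoyl chloride (2.3 equiv)
Product: 5 3,3'-[(4S,5S)-2,2-dimethyl-1,3-dioxolane-4,5-diyl]bis[1-(2,6-dimethoxyphenyl)prop-2-yn-1-one]
Conditions: PdCl2(PPh3)2 (4 mol %), CuI (8 mol %), Et3N (3 equiv), THF, rt
Reagents that add atoms: none
Why: Acyl Sonogashira coupling of an aroyl chloride with a terminal alkyne gives the ynone directly at room temperature, the acetonide is inert to these conditions, and no stereocentre is touched.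

**Step 3**
Reactants: 6 4-methylfuran-2(5H)-one
Product: 7 tert-butyl(dimethyl)[(4-methylfuran-2-yl)oxy]silane
Conditions: TBSOTf, Et3N, CH2Cl2, 0 °C
Reagents that add atoms: tert-butyldimethylsilyl trifluoromethanesulfonate (TBSOTf), CC(C)(C)[Si](C)(C)OS(=O)(=O)C(F)(F)F
Why: Soft enolisation of the butenolide at C5 and O-silylation (silyl dienol ether formation) gives the aromatic 2-silyloxyfuran; there is no stereocentre.

**Step 4**
Reactants: 5 bis-ynone; 7 silyloxyfuran (3 equiv)
Product: 9 (4S,5S)-4,5-bis[3-(tert-butyldimethylsilyloxy)-2-(2,6-dimethoxybenzoyl)-6-hydroxy-5-methylphenyl]-2,2-dimethyl-1,3-dioxolane, via bis-oxanorbornadiene 8 (not isolated)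
Conditions: toluene, 90 °C, sealed tube, 24 h
Reagents that add atoms: none
Why: This is the Diels–Alder reaction of a 2-silyloxyfuran with an ynone followed by ring-opening aromatisation of the 1-silyloxy-7-oxanorbornadiene (a known route to hydroquinone mono-silyl ethers), run in two directions so that both benzene rings form at once; the nucleophilic furan C5 bonds to the ynone β-carbon, which puts the aroyl group next to the silylated oxygen and the methyl group para to the aroyl group on each ring, and the bridgehead centres of 8 vanish on aromatisation.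

**Step 5**
Reactants: 9 bis(silyloxyphenol)
Product: 11 (4S,5S)-4,5-bis[2-(2,6-dimethoxybenzoyl)-3-hydroxy-6-methoxy-5-methylphenyl]-2,2-dimethyl-1,3-dioxolane, via bis-silyl ether 10 (not isolated)
Conditions: MeI, K2CO3, acetone, 50 °C; evaporate; K2CO3 (cat.), MeOH, rt
Reagents that add atoms: iodomethane, CI
Why: Williamson O-methylation can only hit the single free phenol of each ring, and the aryl silyl ether ortho to the ketone is then cleaved by K2CO3/MeOH (standard phenolic silyl ether methanolysis); no stereocentre is affected.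

**Step 6**
Reactants: 11 bis-phenol acetonide
Product: 15 acredinone A, via diol 12 (not isolated), via isobenzofuran carbinol 13 (not isolated), via triketone 14 (not isolated)
Conditions: p-TsOH·H2O (3 equiv), 1,4-dioxane/H2O (9:1), 90 °C, argon
Reagents that add atoms: none
Why: Proposed new method: acid hydrolyses the acetonide to diol 12, one benzylic hydroxyl closes onto the neighbouring aroyl carbonyl and dehydrates to isobenzofuran carbinol 13 (the classical o-acylbenzyl alcohol to isobenzofuran dehydration), ionisation of the remaining furfuryl-type hydroxyl and re-addition of water at the aryl-bearing furan carbon opens the furan to triketone 14 (closest known types: acid hydrolysis of furfuryl alcohols to 1,4-dicarbonyls and the pinacol-type 1,2-diol to ketone dehydration, regiochemically unambiguous here because 12 is C2-symmetric), and the doubly activated methylene of 14 then condenses with the ortho aroyl ketone (intramolecular aldol condensation of a 1,2-diacylbenzene) to the indenone; both stereocentres of 11 are destroyed and none is created.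

**Compound list**
1 | dimethyl (4R,5R)-2,2-dimethyl-1,3-dioxolane-4,5-dicarboxylate | COC(=O)[C@@H]1OC(C)(C)O[C@H]1C(=O)OC | starting material
2 | (4R,5R)-2,2-dimethyl-1,3-dioxolane-4,5-dicarbaldehyde | O=C[C@@H]1OC(C)(C)O[C@H]1C=O | intermediate
3 | (4S,5S)-4,5-diethynyl-2,2-dimethyl-1,3-dioxolane | C#C[C@@H]1OC(C)(C)O[C@H]1C#C | intermediate
4 | 2,6-dimethoxybenzoyl chloride | COc1cccc(OC)c1C(Cl)=O | starting material
5 | 3,3'-[(4S,5S)-2,2-dimethyl-1,3-dioxolane-4,5-diyl]bis[1-(2,6-dimethoxyphenyl)prop-2-yn-1-one] | COc1cccc(OC)c1C(=O)C#C[C@@H]1OC(C)(C)O[C@H]1C#CC(=O)c1c(OC)cccc1OC | intermediate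
6 | 4-methylfuran-2(5H)-one | CC1=CC(=O)OC1 | starting material
7 | tert-butyl(dimethyl)[(4-methylfuran-2-yl)oxy]silane | Cc1coc(O[Si](C)(C)C(C)(C)C)c1 | intermediate
8 | (4S,5S)-2,2-dimethyl-1,3-dioxolane carrying at C4 and at C5 a 3-(2,6-dimethoxybenzoyl)-4-(tert-butyldimethylsilyloxy)-6-methyl-7-oxabicyclo[2.2.1]hepta-2,5-dien-2-yl group (bridgehead centres form as a diastereomer mixture and are left undefined) | COc1cccc(OC)c1C(=O)C2=C([C@@H]3OC(C)(C)O[C@H]3C4=C(C(=O)c5c(OC)cccc5OC)C6(O[Si](C)(C)C(C)(C)C)C=C(C)C4O6)C7OC2(O[Si](C)(C)C(C)(C)C)C=C7C | intermediate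
9 | (4S,5S)-4,5-bis[3-(tert-butyldimethylsilyloxy)-2-(2,6-dimethoxybenzoyl)-6-hydroxy-5-methylphenyl]-2,2-dimethyl-1,3-dioxolane | COc1cccc(OC)c1C(=O)c2c(O[Si](C)(C)C(C)(C)C)cc(C)c(O)c2[C@@H]3OC(C)(C)O[C@H]3c4c(O)c(C)cc(O[Si](C)(C)C(C)(C)C)c4C(=O)c5c(OC)cccc5OC | intermediate
10 | (4S,5S)-4,5-bis[3-(tert-butyldimethylsilyloxy)-2-(2,6-dimethoxybenzoyl)-6-methoxy-5-methylphenyl]-2,2-dimethyl-1,3-dioxolane | COc1cccc(OC)c1C(=O)c2c(O[Si](C)(C)C(C)(C)C)cc(C)c(OC)c2[C@@H]3OC(C)(C)O[C@H]3c4c(OC)c(C)cc(O[Si](C)(C)C(C)(C)C)c4C(=O)c5c(OC)cccc5OC | intermediate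
11 | (4S,5S)-4,5-bis[2-(2,6-dimethoxybenzoyl)-3-hydroxy-6-methoxy-5-methylphenyl]-2,2-dimethyl-1,3-dioxolane | COc1cccc(OC)c1C(=O)c2c(O)cc(C)c(OC)c2[C@@H]3OC(C)(C)O[C@H]3c4c(OC)c(C)cc(O)c4C(=O)c5c(OC)cccc5OC | intermediate
12 | (1S,2S)-1,2-bis[2-(2,6-dimethoxybenzoyl)-3-hydroxy-6-methoxy-5-methylphenyl]ethane-1,2-diol | COc1cccc(OC)c1C(=O)c2c(O)cc(C)c(OC)c2[C@H](O)[C@@H](O)c3c(OC)c(C)cc(O)c3C(=O)c4c(OC)cccc4OC | intermediate
13 | (S)-[2-(2,6-dimethoxybenzoyl)-3-hydroxy-6-methoxy-5-methylphenyl][3-(2,6-dimethoxyphenyl)-4-hydroxy-7-methoxy-6-methyl-2-benzofuran-1-yl]methanol | COc1cccc(OC)c1C(=O)c2c(O)cc(C)c(OC)c2[C@H](O)c3oc(c4c(OC)cccc4OC)c5c(O)cc(C)c(OC)c35 | intermediate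
14 | 1,2-bis[2-(2,6-dimethoxybenzoyl)-3-hydroxy-6-methoxy-5-methylphenyl]ethan-1-one | COc1cccc(OC)c1C(=O)c2c(O)cc(C)c(OC)c2CC(=O)c3c(OC)c(C)cc(O)c3C(=O)c4c(OC)cccc4OC | intermediate
15 | acredinone A, 2-[2-(2,6-dimethoxybenzoyl)-3-hydroxy-6-methoxy-5-methylphenyl]-3-(2,6-dimethoxyphenyl)-4-hydroxy-7-methoxy-6-methyl-1H-inden-1-one | COc1cccc(OC)c1C(=O)c1c(O)cc(C)c(OC)c1C1=C(c2c(OC)cccc2OC)c2c(O)cc(C)c(OC)c2C1=O | target

**Step count and risk**
Total step count: 6. Longest linear sequence: 5 steps (1 → 3 → 5 → 9 → 11 → 15); step 3 is a one-step side branch.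

The three steps most likely to fail:

Step 6 (acid cascade). The diol could rearrange by aryl shift to a diarylacetaldehyde, stall at cyclic ketals, or lose material through the air-sensitive isobenzofuran. Fallback, setting out from 11: cleave the acetonide under mild conditions (80% aqueous AcOH, 40 °C) and isolate diol 12. Oxidise one carbinol through the stannylene acetal (Bu2SnO, then NBS) to (2S)-1,2-bis[2-(2,6-dimethoxybenzoyl)-3-hydroxy-6-methoxy-5-methylphenyl]-2-hydroxyethan-1-one F1. Remove the remaining α-hydroxyl reductively (Zn, AcOH, 60 °C) to reach triketone 14, and close 14 to 15 with p-TsOH in warm toluene. This replaces the cationic diol-to-ketone transposition by a redox sequence and comes back to the route at 14.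

Step 4 (two-directional cycloaddition). The congested bond between the methyl-flanked furan C5 and the branched ynone β-carbon may form slowly, and open-chain Michael adducts or mono-adducts may result. Fallback, setting out from 5: change the diene to 3-methyl-2,5-bis(trimethylsilyloxy)furan F2 (made from methylsuccinic anhydride, TMSCl, Et3N, ZnCl2). Its two-fold Diels–Alder reaction with 5 (toluene, 60 °C) gives the bis(1,4-disilyloxy-7-oxanorbornadiene) F3. Hydrolytic work-up collapses this to 3,3'-[(4S,5S)-2,2-dimethyl-1,3-dioxolane-4,5-diyl]bis[2-(2,6-dimethoxybenzoyl)-5-methylcyclohexa-2,5-diene-1,4-dione] F4. Reduction with Na2S2O4 gives (4S,5S)-4,5-bis[2-(2,6-dimethoxybenzoyl)-3,6-dihydroxy-5-methylphenyl]-2,2-dimethyl-1,3-dioxolane F5. Chelation-controlled methylation of the hydroxyl that is not hydrogen-bonded to the ketone on each ring (MeI, K2CO3, acetone) comes back to the route at 11. The methyl regiochemistry is less secure with this diene.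

Step 2 (acyl Sonogashira with a di-ortho-substituted aroyl chloride). Coupling may be slow, and the ynone may suffer amine addition. Fallback, setting out from 3: deprotonate both alkynes (n-BuLi, THF, −78 °C) and add 2,6-dimethoxybenzaldehyde to give 3,3'-[(4S,5S)-2,2-dimethyl-1,3-dioxolane-4,5-diyl]bis[1-(2,6-dimethoxyphenyl)prop-2-yn-1-ol] F6 (carbinol epimers, of no consequence). Oxidise F6 with MnO2 (CH2Cl2, rt), which comes back to the route at 5.

**Further compounds**
F1 | step 6 | (2S)-1,2-bis[2-(2,6-dimethoxybenzoyl)-3-hydroxy-6-methoxy-5-methylphenyl]-2-hydroxyethan-1-one | COc1cccc(OC)c1C(=O)c2c(O)cc(C)c(OC)c2[C@H](O)C(=O)c3c(OC)c(C)cc(O)c3C(=O)c4c(OC)cccc4OC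
F2 | step 4 | 3-methyl-2,5-bis(trimethylsilyloxy)furan | Cc1cc(O[Si](C)(C)C)oc1O[Si](C)(C)C
F3 | step 4 | (4S,5S)-2,2-dimethyl-1,3-dioxolane carrying at C4 and at C5 a 3-(2,6-dimethoxybenzoyl)-6-methyl-1,4-bis(trimethylsilyloxy)-7-oxabicyclo[2.2.1]hepta-2,5-dien-2-yl group (bridgehead centres undefined, mixture) | COc1cccc(OC)c1C(=O)C2=C([C@@H]3OC(C)(C)O[C@H]3C4=C(C(=O)c5c(OC)cccc5OC)C6(O[Si](C)(C)C)C=C(C)C4(O[Si](C)(C)C)O6)C7(O[Si](C)(C)C)OC2(O[Si](C)(C)C)C=C7C
F4 | step 4 | 3,3'-[(4S,5S)-2,2-dimethyl-1,3-dioxolane-4,5-diyl]bis[2-(2,6-dimethoxybenzoyl)-5-methylcyclohexa-2,5-diene-1,4-dione] | COc1cccc(OC)c1C(=O)C2=C([C@@H]3OC(C)(C)O[C@H]3C4=C(C(=O)c5c(OC)cccc5OC)C(=O)C=C(C)C4=O)C(=O)C(C)=CC2=O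
F5 | step 4 | (4S,5S)-4,5-bis[2-(2,6-dimethoxybenzoyl)-3,6-dihydroxy-5-methylphenyl]-2,2-dimethyl-1,3-dioxolane | COc1cccc(OC)c1C(=O)c2c(O)cc(C)c(O)c2[C@@H]3OC(C)(C)O[C@H]3c4c(O)c(C)cc(O)c4C(=O)c5c(OC)cccc5OC
F6 | step 2 | 3,3'-[(4S,5S)-2,2-dimethyl-1,3-dioxolane-4,5-diyl]bis[1-(2,6-dimethoxyphenyl)prop-2-yn-1-ol] (carbinol centres undefined, mixture) | COc1cccc(OC)c1C(O)C#C[C@@H]1OC(C)(C)O[C@H]1C#CC(O)c1c(OC)cccc1OC
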